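## The problem

The target is a cis-fused 2,6-diaryl-3,7-dioxabicyclo[3.3.0]octane with fusion carbons C1 and C5, aryl-bearing carbons C2 and C6 and methylenes C4 and C8; ring A is C1–C2–O3–C4–C5 and ring B is C5–C6–O7–C8–C1. Each of the two syringyl oxygens is bonded to C8 of a guaiacylglycerol chain (C7 benzylic carbinol, C8 aryloxy carbon, C9 CH2OH). One phenol carries a single chain (unit 3); the other carries a chain (unit 2) whose guaiacyl oxygen carries a further chain (unit 1), so the two ends of a C2-symmetric skeleton must be told apart by orthogonal protection from the start. There are ten stereocentres: the core is (1S,2R,5S,6R) with both aryl groups exo, unit 1 is erythro (7R,8S), unit 2 threo (7R,8R) and unit 3 erythro (7S,8R). Within the core one centre can steer the others (C6 directs the fusion carbons, and these direct C2), but the six arm centres are too remote for substrate control and need reagent control in both the threo and the erythro series. The benzylic C–O bonds at C2 and C6 and the C7 carbinols lie para to oxygen on electron-rich rings, so they ionise under acid and are open to hydrogenolysis; the phenols are oxidisable, so everything should stay masked until a final non-acidic, non-reductive deprotection. The enabling feature is in ring A: the unit aryl–C2H–O3–C4H2 spans the fusion bond C1–C5, which is a carbonyl ylide laid across an alkene; if that alkene is the C1=C5 bond of a butenolide that is ring B at the lactone level (C8 carbonyl, C6 stereocentre), one cycloaddition completes the bicycle and sets C1, C2 and C5 from C6.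

## Retrosynthesis

**44 ⇐ 43.** The last operation only removes four silyl groups (two aryl, two primary alkyl) with buffered fluoride. This keeps acid, hydrogen and oxidants away from the finished polyol; 43 already has every C–C and C–O bond and every stereocentre of 44.

**43 ⇐ 42 ⇐ 32 + 40.** The C7–C8 bond of unit 2 is cut (aldol). Against growing unit 1 on a finished unit 2, this cut is convergent: the whole outer unit arrives as aldehyde 40. The boron-mediated syn aldol of a glycolyl imide gives the threo pair that unit 2 needs without correction. The forward reaction must deliver (7R,8R) from the (S)-configured auxiliary through enolate 41, and the following hydride step must remove the auxiliary and both ester groups.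

**32 ⇐ 31 ⇐ 30 ⇐ 29 ⇐ 28 ⇐ 27 ⇐ 25 + 24; 25 ⇐ 18 + 20.** Unit 3 is cut at C7–C8 in the same way (enolate 26 of imide 25 with aldehyde 24), after the O–CH2 bond to the core phenol has been made by alkylation of 18 with 20. The syn aldol can only give threo, so the erythro relationship is reached by inverting C7 (31 → 32). The inversion is placed after debenzylation (29 → 30), so that no benzylic ester meets hydrogen, and after the second phenol has been capped as the next glycolyl imide (30 → 31), so that no free phenol competes as nucleophile. Each precursor is simpler by one protecting group or one stereocentre.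

**40 ⇐ 39 ⇐ 38 ⇐ 37 ⇐ 36 ⇐ 34 + 24; 34 ⇐ 33 + 22.** Unit 1 is built on isoeugenol 33 by the same alkylation, syn aldol (enolate 35), reduction and inversion, with the (R)-configured auxiliary. The propenyl group is a latent formyl group: it is inert to the enolisation, which a free aldehyde on the same molecule would not be, and is unmasked by oxidative cleavage (39 → 40).

**18 ⇐ 17 ⇐ 15 ⇐ 14.** The only redox adjustment of the core: the O7–C8 ether of ring B is traced back to lactone 14 through diol 15 and its primary sulfonate 16. Closing through the primary carbon leaves the C6–O bond intact, which an acid-mediated closure through the benzylic cation would not. Removal of the allyl group from 17 then frees the first phenol.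

**14 ⇐ 5 + 11 (key cut).** C1–C2 and C4–C5 are cut together. The competing cuts that form one of these bonds at a time leave more steps after them and set C2 or C6 separately. Here the precursors are an achiral acetal and a butenolide with one stereocentre, and the forward step must control regiochemistry, facial selectivity and the orientation of the aryl group. The allyl ether is placed on the ylide partner and the benzyl ether on the butenolide because the butenolide is made by metathesis and cannot carry a second alkene. A 4-methoxybenzyl ether was not used: it would meet silyl triflate in the key step, and its acidic or oxidative removal threatens the benzylic ethers of the core.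

**5 ⇐ 2 ⇐ 1 (+ two molecules of 3); 11 ⇐ 10 ⇐ 8 ⇐ 6 ⇐ 1 (+ 7, 9).** Both partners come from syringaldehyde 1. The acetal 5 is reached through dimethyl acetal 4, whose two methoxy groups are exchanged for two molecules of 3. The butenolide 11 arises by vinyl addition, enzymatic resolution that installs the acrylate on the (R)-carbinol, and ring-closing metathesis under neutral conditions, so that the base-sensitive C6–H is not put at risk.

## Roads not taken

**Alternative 1:** The cuts are C5–C6 and C1–C2, but no ring is closed. The lithium anion of dithiane A3 (from 6) adds 1,4 to the menthyloxy butenolide A2, and the lactone enolate is trapped by aldehyde 2 to give the trans,trans lactone A1 (acetal carbon = future C4, lactone carbonyl = future C8).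
- Merits: every reaction type is established in lignan chemistry, the two differently protected aryl groups enter in one operation, and the acetal auxiliary fixes C5 and through it C1.
- Weak points: the dithiane must be removed beside an allyl ether and electron-rich arenes; C6 is created later by a separate ketone reduction; the C2 carbinol comes from an aldol with uncertain facial control; a tetraol must finally be closed twice; and this enantiomer needs A2 in the less common antipodal series of its terpene auxiliary.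
- Comparison: about six operations separate A1 from the stage of 17, against two from 14. In precedent this road is clearly ahead, and it is therefore kept as the fallback for the key step. Against it the chosen plan sets a C6 centre fixed before the key step and the formation of C1, C2, C5 and ring A together.

**Alternative 2:** The cuts are C1–C5 and O7–C6. Cp2TiCl (trivalent titanium) opens the oxirane of epoxy ether A5 to the C1 radical, 5-exo closure onto the cinnamyl double bond forms C1–C5 and ring A, and oxidation of the benzylic position with iodine lets the titanium alkoxide O7 close ring B, giving A4.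
- Merits: two rings and the fusion bond in one flask, no lactone to reduce, a reaction type known for this lignan class. A4 is the functional equal of 17 and would save two steps after the key step.
- Weak points: C2 of A5 must be made enantiopure and its allylic ether bond formed by alkylation with a partner that ionises easily; C1 and C5 follow from C2 only through a radical transition state; C6 is set last through a benzylic radical or cation, the centre that epimerises most easily.
- Comparison: this road is shorter and precedented, which the chosen plan cannot match. Its weakest stereocentre, C6, is the strongest of the chosen plan, where it is carried enantiopure in 11 and its C–O bond is never broken.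

**Alternative 3:** The cut is C1–C5 alone. The bis(silyl ketene acetal) of diolide A7 is oxidised so that the two α-carbons couple across the eight-membered ring, giving bis-lactone A6.
- Merits: all four core centres derive from the single stereocentre of the β-hydroxy acid A8, the symmetry halves the work, and oxidative enolate coupling is a known reaction type.
- Weak points: head-to-tail dimerisation of A8 to A7 competes with β-elimination of its hydroxyl group; a transannular coupling in such a ring has no close model; A6 lies two oxidation levels above the core and needs double reduction and double closure; both phenols carry the same benzyl group, so the two different arms could only follow a statistical mono-deprotection.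
- Comparison: both plans contain one unprecedented step, so neither is safer there, and this road sets C1–C5 and the whole core from a single stereogenic monomer. The chosen plan delivers the two phenols differentiated, which a symmetric route cannot.

Key step: step 7

Remarks.
- The core is C2-symmetric (the axis exchanges C1/C5, C2/C6 and the two aryl groups), so it is immaterial which aryl group receives which arm; 44 is written in the orientation of the target.
- Commercial trans-isoeugenol 33 is assumed; its alkene geometry is irrelevant because the alkene is cleaved in step 26.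
- Shorthand in names: "core" is (1S,2R,5S,6R)-2,6-bis(3,5-dimethoxyphenyl)-3,7-dioxabicyclo[3.3.0]octane, whose para oxygens are O-a (aryl on C2) and O-b (aryl on C6). A "chain" is O–C8H(C9H2–O)–C7H(O)–aryl, bonded through the C8 oxygen. Ar(T) is 3-methoxy-4-(triisopropylsilyloxy)phenyl; Xc(S) and Xc(R) are (4S)- and (4R)-4-benzyl-2-oxooxazolidin-3-yl; TBS = tert-butyldimethylsilyl, TIPS = triisopropylsilyl, PNB = 4-nitrobenzoyl.

## Route

Step 1
Reactants: 1 syringaldehyde
Product: 2 4-(allyloxy)-3,5-dimethoxybenzaldehyde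
Conditions: allyl bromide, K2CO3, DMF, 50 °C
Reagents that add atoms: allyl bromide C=CCBr
Why: Williamson etherification of the acidic, hindered phenol; the allyl ether tolerates silyl triflate, fluoride and hydride and is later removed by zerovalent palladium without touching the benzyl ether.

Step 2
Reactants: 2 4-(allyloxy)-3,5-dimethoxybenzaldehyde; 3 (trimethylsilyl)methanol
Product: 5 4-(allyloxy)-3,5-dimethoxybenzaldehyde bis[(trimethylsilyl)methyl] acetal, via dimethyl acetal 4 (not isolated)
Conditions: HC(OMe)3, MeOH, TsOH (cat.), rt; evaporate; then 3 (3 equiv, two of which are taken up), PPTS (cat.), toluene, 90 °C, MeOH distilled off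
Reagents that add atoms: (trimethylsilyl)methanol (second equivalent of 3) C[Si](C)(C)CO
Why: Orthoformate acetalisation followed by acid-catalysed transacetalisation, in which two molecules of 3 replace the two methoxy groups of 4 and the equilibrium is driven by removal of methanol. The symmetric acetal ensures that whichever alkoxy group leaves on ionisation, the oxocarbenium ion keeps a CH2SiMe3 arm.

Step 3
Reactants: 1 syringaldehyde
Product: 6 4-(benzyloxy)-3,5-dimethoxybenzaldehyde
Conditions: BnBr, K2CO3, DMF, 50 °C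
Reagents that add atoms: benzyl bromide BrCc1ccccc1
Why: Williamson etherification; the benzyl ether is inert to Grignard reagent, lipase, metathesis catalyst and the key step, and is orthogonal to allyl.

Step 4
Reactants: 6 4-(benzyloxy)-3,5-dimethoxybenzaldehyde; 7 vinylmagnesium bromide
Product: 8 rac-1-[4-(benzyloxy)-3,5-dimethoxyphenyl]prop-2-en-1-ol
Conditions: THF, −78 to 0 °C; aq. NH4Cl
Reagents that add atoms: none
Why: Grignard 1,2-addition to the aldehyde; the racemic carbinol is resolved in the next step.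

Step 5
Reactants: 8 rac-1-[4-(benzyloxy)-3,5-dimethoxyphenyl]prop-2-en-1-ol; 9 vinyl acrylate
Product: 10 (1R)-1-[4-(benzyloxy)-3,5-dimethoxyphenyl]prop-2-en-1-yl acrylate
Conditions: Novozym 435 (immobilised Candida antarctica lipase B), BHT (cat.), toluene, 30 °C, stopped near half conversion
Reagents that add atoms: none
Why: Lipase-catalysed kinetic resolution by irreversible transesterification; the empirical rule for secondary carbinols with one large (aryl) and one medium (vinyl) group predicts acylation of the (R)-enantiomer, so the acrylate needed for metathesis should form directly with the right configuration and the unreacted (S)-alcohol is separated.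

Step 6
Reactants: 10 (1R)-1-[4-(benzyloxy)-3,5-dimethoxyphenyl]prop-2-en-1-yl acrylate
Product: 11 (5R)-5-[4-(benzyloxy)-3,5-dimethoxyphenyl]furan-2(5H)-one
Conditions: second-generation Grubbs catalyst (H2IMes)(PCy3)Cl2Ru=CHPh (5 mol%), CH2Cl2 (0.01 M), 40 °C
Reagents that add atoms: none
Why: Ring-closing metathesis of the acrylate of an allylic alcohol gives the butenolide under neutral conditions, so the doubly activated C–H at the stereocentre never meets base and the configuration is carried over unchanged.

Step 7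
Reactants: 5 4-(allyloxy)-3,5-dimethoxybenzaldehyde bis[(trimethylsilyl)methyl] acetal; 11 (5R)-5-[4-(benzyloxy)-3,5-dimethoxyphenyl]furan-2(5H)-one
Product: 14 (1R,2R,5S,6R)-2-[4-(allyloxy)-3,5-dimethoxyphenyl]-6-[4-(benzyloxy)-3,5-dimethoxyphenyl]-3,7-dioxabicyclo[3.3.0]octan-8-one, via oxocarbenium triflate 12 (not isolated), via carbonyl ylide 13 (not isolated)
Conditions: 5 (1.5 equiv), TMSOTf (1.5 equiv), CH2Cl2, −78 °C; then 11 (1 equiv) and CsF (4 equiv), MeCN, −40 to 0 °C
Reagents that add atoms: none
Why: Proposed new method: TMSOTf should ionise one arm of acetal 5 to the aryl-conjugated oxocarbenium triflate 12, which still carries a CH2SiMe3 group on oxygen, and fluoride should then remove silicon to release the non-stabilised carbonyl ylide 13 in the presence of 11; the closest known reaction type is the fluoride-triggered 1,3-elimination of silylmethyl ethers to carbonyl ylides with (3+2) addition to electron-poor alkenes, together with the analogous silylmethylamine route to azomethine ylides that add to butenolides. The donor aryl group keeps positive character on the benzylic carbon, so the larger HOMO coefficient of 13 lies on the CH2 terminus, which should bond to the β-carbon C5 of the butenolide (largest LUMO coefficient) while the benzylic carbon bonds to the α-carbon C1. Ring A closes by a concerted cycloaddition, suprafacial on both partners, in which C1–C2 and C4–C5 form together; a stepwise Michael addition would have to finish with a 5-endo-trig closure and is not expected. Suprafacial addition to the ring alkene makes the fusion cis, and approach of the dipole on the face opposite the C6 aryl group fixes C1 and C5 relative to the existing centre C6. C2 is set by the orientation of the ylide: the transition state that turns its aryl group away from the lactone ring (exo) gives the required 2-exo aryl group and is favoured sterically. The step therefore needs CH2-to-C5 regiochemistry (ylide polarisation), anti facial approach (C6 aryl group) and exo orientation (sterics), and it needs C6 to survive, which is why the silyl triflate is consumed before 11 and fluoride are added cold.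

Step 8
Reactants: 14 the bicyclic lactone
Product: 15 (R)-[4-(benzyloxy)-3,5-dimethoxyphenyl]{(3S,4S,5R)-5-[4-(allyloxy)-3,5-dimethoxyphenyl]-4-(hydroxymethyl)oxolan-3-yl}methanol
Conditions: LiAlH4, THF, 0 °C
Reagents that add atoms: none
Why: Hydride reduction of the lactone opens ring B to the primary alcohol (C8) and the benzylic carbinol (C6) without touching a stereocentre; allyl and benzyl ethers are inert.

Step 9
Reactants: 15 the diol
Product: 17 (1S,2R,5S,6R)-2-[4-(allyloxy)-3,5-dimethoxyphenyl]-6-[4-(benzyloxy)-3,5-dimethoxyphenyl]-3,7-dioxabicyclo[3.3.0]octane, via primary tosylate 16 (not isolated)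
Conditions: TsCl (1.1 equiv), Et3N, DMAP (cat.), CH2Cl2, 0 °C; then KOtBu, THF, 0 °C to rt
Reagents that add atoms: none
Why: Selective sulfonylation of the primary hydroxyl followed by intramolecular Williamson etherification (5-exo-tet) by the C6 alkoxide re-forms ring B at the ether level; the C6–O bond is never broken, so C6 and its exo aryl group are retained.

Step 10
Reactants: 17 the allyl/benzyl-protected core
Product: 18 4-[(1S,2R,5S,6R)-6-(4-benzyloxy-3,5-dimethoxyphenyl)-3,7-dioxabicyclo[3.3.0]octan-2-yl]-2,6-dimethoxyphenol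
Conditions: Pd(PPh3)4 (5 mol%), morpholine, THF, rt
Reagents that add atoms: none
Why: Tsuji–Trost deallylation: zerovalent palladium transfers the allyl group to morpholine and frees one syringyl phenol, leaving the benzyl ether and the benzylic ring ethers untouched.

Step 11
Reactants: 19 (S)-4-benzyloxazolidin-2-one
Product: 20 (S)-4-benzyl-3-(bromoacetyl)oxazolidin-2-one
Conditions: n-BuLi, THF, −78 °C; then BrCH2COBr
Reagents that add atoms: bromoacetyl bromide BrCC(Br)=O
Why: N-acylation of the lithiated oxazolidinone at the acyl bromide, which is far more electrophilic than the alkyl bromide; standard preparation of a haloacetyl imide.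

Step 12
Reactants: 21 (R)-4-benzyloxazolidin-2-one
Product: 22 (R)-4-benzyl-3-(bromoacetyl)oxazolidin-2-one
Conditions: n-BuLi, THF, −78 °C; then BrCH2COBr
Reagents that add atoms: bromoacetyl bromide BrCC(Br)=O
Why: As step 11, in the enantiomeric series needed for unit 1.

Step 13
Reactants: 23 vanillin
Product: 24 3-methoxy-4-(triisopropylsilyloxy)benzaldehyde
Conditions: TIPSCl, imidazole, DMF, rt
Reagents that add atoms: chlorotri(propan-2-yl)silane CC(C)[Si](Cl)(C(C)C)C(C)C
Why: Silylation of the phenol; the bulky aryl silyl ether should tolerate carbonate, boron triflate, borohydride and hydrogenation and leaves with fluoride at the end.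

Step 14
Reactants: 18 the mono-phenol; 20 (S)-4-benzyl-3-(bromoacetyl)oxazolidin-2-one
Product: 25 core with O-a–CH2C(=O)Xc(S) and O-b benzyl
Conditions: K2CO3, acetone, rt
Reagents that add atoms: none
Why: SN2 displacement at the activated α-bromo imide by the phenoxide installs the glycolyl imide in one step; dry carbonate leaves the imide intact.

Step 15
Reactants: 25 the glycolyl imide; 24 3-methoxy-4-(triisopropylsilyloxy)benzaldehyde
Product: 27 syn-aldol adduct: core with O-a–CH[C(=O)Xc(S)]–CH(OH)Ar(T) of (2S,3R) configuration and O-b benzyl, via boron enolate 26 (not isolated)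
Conditions: Bu2BOTf, iPr2NEt, CH2Cl2, −78 to 0 °C; then 24, −78 to 0 °C; pH 7 buffer, MeOH, H2O2, 0 °C
Reagents that add atoms: none
Why: Evans syn aldol: the (Z)-boron enolate reacts through a chair (Zimmerman–Traxler) transition state on the face away from the benzyl group of the auxiliary, which sets both new centres, (2S,3R) in the propanoyl unit and (7R,8R) threo in the chain after reduction; aryloxyacetyl imides and aryl aldehydes are established partners for this reaction.

Step 16
Reactants: 27 the aldol adduct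
Product: 28 core with O-a chain (7R,8R) carrying free 7-OH and 9-OH and Ar(T); O-b benzyl
Conditions: LiBH4, THF, H2O (1 equiv), 0 °C
Reagents that add atoms: none
Why: Reductive cleavage of the N-acyl oxazolidinone gives the primary alcohol C9 and returns the auxiliary; no stereocentre is involved.

Step 17
Reactants: 28 the threo diol
Product: 29 core with O-a chain (7R,8R) carrying 7-OH and 9-OTBS and Ar(T); O-b benzyl
Conditions: TBSCl, imidazole, CH2Cl2, 0 °C
Reagents that add atoms: tert-butylchlorodimethylsilane CC(C)(C)[Si](C)(C)Cl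
Why: The primary hydroxyl is silylated much faster than the hindered secondary benzylic one, which is left free for the later inversion.

Step 18
Reactants: 29 the mono-silyl ether
Product: 30 core with O-a chain (7R,8R) carrying 7-OH and 9-OTBS and Ar(T); O-b free phenol
Conditions: H2 (1 atm), Pd/C, EtOAc, rt, monitored
Reagents that add atoms: none
Why: Hydrogenolysis of the aryl benzyl ether, the most labile C–O bond present under neutral conditions; it is done while C7 carries a free hydroxyl and not an ester, because a benzylic ester would be cleaved as well.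

Step 19
Reactants: 30 the phenol; 20 (S)-4-benzyl-3-(bromoacetyl)oxazolidin-2-one
Product: 31 core with O-a chain (7R,8R) carrying 7-OH and 9-OTBS and Ar(T); O-b–CH2C(=O)Xc(S)
Conditions: K2CO3, acetone, rt
Reagents that add atoms: none
Why: As step 14; only the phenol is acidic enough to be alkylated under carbonate, the benzylic alcohol is not.

Step 20
Reactants: 31 the threo alcohol
Product: 32 core with O-a chain (7S,8R) carrying 7-OPNB and 9-OTBS and Ar(T); O-b–CH2C(=O)Xc(S)
Conditions: 4-nitrobenzoic acid, PPh3, DIAD, THF, 0 °C to rt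
Reagents that add atoms: 4-nitrobenzoic acid OC(=O)c1ccc(cc1)[N+](=O)[O-]
Why: Mitsunobu esterification: SN2 displacement of the oxyphosphonium group by carboxylate inverts C7 and turns threo (7R,8R) into erythro (7S,8R); the ester then masks O7 during the next aldol.

Step 21
Reactants: 33 trans-isoeugenol; 22 (R)-4-benzyl-3-(bromoacetyl)oxazolidin-2-one
Product: 34 (4R)-4-benzyl-3-({2-methoxy-4-[(E)-prop-1-enyl]phenoxy}acetyl)oxazolidin-2-one
Conditions: K2CO3, acetone, rt
Reagents that add atoms: none
Why: Phenoxide SN2 alkylation as in step 14; the propenyl group serves as a latent formyl group that is inert to the enolisation to follow.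

Step 22
Reactants: 34 the isoeugenyl glycolyl imide; 24 3-methoxy-4-(triisopropylsilyloxy)benzaldehyde
Product: 36 (4R)-4-benzyl-3-[(2R,3S)-3-hydroxy-2-{2-methoxy-4-[(E)-prop-1-enyl]phenoxy}-3-Ar(T)-propanoyl]oxazolidin-2-one, via boron enolate 35 (not isolated)
Conditions: Bu2BOTf, iPr2NEt, CH2Cl2, −78 to 0 °C; then 24, −78 to 0 °C; pH 7 buffer, MeOH, H2O2, 0 °C
Reagents that add atoms: none
Why: Evans syn aldol with the enantiomeric auxiliary; the same chair transition state gives the mirror-image threo pair, (2R,3S) in the adduct and (7S,8S) in the chain.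

Step 23
Reactants: 36 the aldol adduct
Product: 37 (1S,2S)-2-{2-methoxy-4-[(E)-prop-1-enyl]phenoxy}-1-Ar(T)-propane-1,3-diol
Conditions: LiBH4, THF, H2O (1 equiv), 0 °C
Reagents that add atoms: none
Why: Reductive removal of the auxiliary as in step 16.

Step 24
Reactants: 37 the threo diol
Product: 38 (1S,2S)-3-(tert-butyldimethylsilyloxy)-2-{2-methoxy-4-[(E)-prop-1-enyl]phenoxy}-1-Ar(T)-propan-1-ol
Conditions: TBSCl, imidazole, CH2Cl2, 0 °C
Reagents that add atoms: tert-butylchlorodimethylsilane CC(C)(C)[Si](C)(C)Cl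
Why: Selective silylation of the primary hydroxyl as in step 17.

Step 25
Reactants: 38 the threo alcohol
Product: 39 (1R,2S)-3-(tert-butyldimethylsilyloxy)-2-{2-methoxy-4-[(E)-prop-1-enyl]phenoxy}-1-Ar(T)-propyl 4-nitrobenzoate
Conditions: 4-nitrobenzoic acid, PPh3, DIAD, THF, 0 °C to rt
Reagents that add atoms: 4-nitrobenzoic acid OC(=O)c1ccc(cc1)[N+](=O)[O-]
Why: Mitsunobu inversion at C7 as in step 20 converts (7S,8S) into the erythro pair (7R,8S) of unit 1.

Step 26
Reactants: 39 the erythro ester
Product: 40 (1R,2S)-3-(tert-butyldimethylsilyloxy)-2-(4-formyl-2-methoxyphenoxy)-1-Ar(T)-propyl 4-nitrobenzoate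
Conditions: K2OsO4·2H2O (cat.), NaIO4, 2,6-lutidine, dioxane/H2O, rt
Reagents that add atoms: sodium periodate [Na+].[O-]I(=O)(=O)=O
Why: Lemieux–Johnson cleavage: dihydroxylation of the electron-rich styrene-type alkene and periodate scission of the diol give the aryl aldehyde; esters and silyl ethers are inert.

Step 27
Reactants: 32 the core imide with erythro unit 3; 40 the unit 1 aldehyde
Product: 42 union aldol adduct: core with O-a chain as in 32 and O-b–CH[C(=O)Xc(S)]–CH(OH)–aryl of (2S,3R) configuration whose aryl is the 3-methoxy-4-oxyphenyl ring of 40, via boron enolate 41 (not isolated)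
Conditions: Bu2BOTf, iPr2NEt, CH2Cl2, −78 to 0 °C; then 40, −78 to 0 °C; pH 7 buffer, MeOH, H2O2, 0 °C
Reagents that add atoms: none
Why: Evans syn aldol as in step 15, now joining the two halves; the (S)-auxiliary sets the threo pair (7R,8R) of unit 2, and boron enolates do not attack the two ester groups.

Step 28
Reactants: 42 the union aldol adduct
Product: 43 core with unit 3 (7S,8R: 7-OH, 9-OTBS, Ar(T)) on O-a and unit 2 (7R,8R: 7-OH, 9-OH) on O-b whose aryl oxygen carries unit 1 (7R,8S: 7-OH, 9-OTBS, Ar(T))
Conditions: LiBH4 (excess), MeOH, THF, 0 °C to rt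
Reagents that add atoms: none
Why: Borohydride reduces the imide to the primary alcohol C9 of unit 2 and reduces both activated 4-nitrobenzoate esters, freeing the two C7 hydroxyls; silyl ethers and the nitro group of the leaving fragment are not affected.

Step 29
Reactants: 43 the tetrasilyl ether
Product: 44 the target, CNP0316493.1
Conditions: Bu4NF, AcOH, THF, 0 °C to rt
Reagents that add atoms: none
Why: Fluoride-mediated desilylation of the two aryl and two primary alkyl silyl ethers, buffered with acetic acid so that the freed phenols are not left as phenoxides beside benzylic carbinols.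

## Compound list

1 | syringaldehyde (4-hydroxy-3,5-dimethoxybenzaldehyde) | COc1cc(C=O)cc(OC)c1O | starting material
2 | 4-(allyloxy)-3,5-dimethoxybenzaldehyde | COc1cc(C=O)cc(OC)c1OCC=C | intermediate
3 | (trimethylsilyl)methanol | C[Si](C)(C)CO | starting material
4 | 4-(allyloxy)-3,5-dimethoxybenzaldehyde dimethyl acetal | COc1cc(cc(OC)c1OCC=C)C(OC)OC | intermediate
5 | 4-(allyloxy)-3,5-dimethoxybenzaldehyde bis[(trimethylsilyl)methyl] acetal | COc1cc(cc(OC)c1OCC=C)C(OC[Si](C)(C)C)OC[Si](C)(C)C | intermediate
6 | 4-(benzyloxy)-3,5-dimethoxybenzaldehyde | COc1cc(C=O)cc(OC)c1OCc1ccccc1 | intermediate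
7 | vinylmagnesium bromide | C=C[Mg]Br | starting material
8 | rac-1-[4-(benzyloxy)-3,5-dimethoxyphenyl]prop-2-en-1-ol | COc1cc(cc(OC)c1OCc1ccccc1)C(O)C=C | intermediate
9 | vinyl acrylate | C=CC(=O)OC=C | starting material
10 | (1R)-1-[4-(benzyloxy)-3,5-dimethoxyphenyl]prop-2-en-1-yl acrylate | C=CC(=O)O[C@H](C=C)c1cc(OC)c(OCc2ccccc2)c(OC)c1 | intermediate
11 | (5R)-5-[4-(benzyloxy)-3,5-dimethoxyphenyl]furan-2(5H)-one | C1=CC(=O)O[C@H]1c1cc(OC)c(OCc2ccccc2)c(OC)c1 | intermediate
12 | [4-(allyloxy)-3,5-dimethoxybenzylidene][(trimethylsilyl)methyl]oxonium trifluoromethanesulfonate | COc1cc(cc(OC)c1OCC=C)C=[O+]C[Si](C)(C)C.[O-]S(=O)(=O)C(F)(F)F | intermediate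
13 | carbonyl ylide: [4-(allyloxy)-3,5-dimethoxybenzylidene]oxonium methanide | COc1cc(cc(OC)c1OCC=C)C=[O+][CH2-] | intermediate
14 | (1R,2R,5S,6R)-2-[4-(allyloxy)-3,5-dimethoxyphenyl]-6-[4-(benzyloxy)-3,5-dimethoxyphenyl]-3,7-dioxabicyclo[3.3.0]octan-8-one | COc1cc(cc(OC)c1OCC=C)[C@@H]1OC[C@@H]2[C@H]1C(=O)O[C@H]2c1cc(OC)c(OCc2ccccc2)c(OC)c1 | intermediate
15 | (R)-[4-(benzyloxy)-3,5-dimethoxyphenyl]{(3S,4S,5R)-5-[4-(allyloxy)-3,5-dimethoxyphenyl]-4-(hydroxymethyl)oxolan-3-yl}methanol | COc1cc(cc(OC)c1OCC=C)[C@@H]1OC[C@@H]([C@@H](O)c2cc(OC)c(OCc3ccccc3)c(OC)c2)[C@H]1CO | intermediate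
16 | primary 4-methylbenzenesulfonate of 15 (tosyl on the CH2OH oxygen, stereocentres as in 15) | COc1cc(cc(OC)c1OCC=C)[C@@H]1OC[C@@H]([C@@H](O)c2cc(OC)c(OCc3ccccc3)c(OC)c2)[C@H]1COS(=O)(=O)c1ccc(C)cc1 | intermediate
17 | (1S,2R,5S,6R)-2-[4-(allyloxy)-3,5-dimethoxyphenyl]-6-[4-(benzyloxy)-3,5-dimethoxyphenyl]-3,7-dioxabicyclo[3.3.0]octane | COc1cc(cc(OC)c1OCC=C)[C@@H]1OC[C@@H]2[C@H]1CO[C@H]2c1cc(OC)c(OCc2ccccc2)c(OC)c1 | intermediate
18 | 4-[(1S,2R,5S,6R)-6-(4-benzyloxy-3,5-dimethoxyphenyl)-3,7-dioxabicyclo[3.3.0]octan-2-yl]-2,6-dimethoxyphenol | COc1cc(cc(OC)c1O)[C@@H]1OC[C@@H]2[C@H]1CO[C@H]2c1cc(OC)c(OCc2ccccc2)c(OC)c1 | intermediate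
19 | (S)-4-benzyloxazolidin-2-one | O=C1OC[C@H](Cc2ccccc2)N1 | starting material
20 | (S)-4-benzyl-3-(bromoacetyl)oxazolidin-2-one | O=C1OC[C@H](Cc2ccccc2)N1C(=O)CBr | intermediate
21 | (R)-4-benzyloxazolidin-2-one | O=C1OC[C@@H](Cc2ccccc2)N1 | starting material
22 | (R)-4-benzyl-3-(bromoacetyl)oxazolidin-2-one | O=C1OC[C@@H](Cc2ccccc2)N1C(=O)CBr | intermediate
23 | vanillin | COc1cc(C=O)ccc1O | starting material
24 | 3-methoxy-4-(triisopropylsilyloxy)benzaldehyde | COc1cc(C=O)ccc1O[Si](C(C)C)(C(C)C)C(C)C | intermediate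
25 | core with O-a–CH2C(=O)Xc(S); O-b benzyl | COc1cc(cc(OC)c1OCC(=O)N1[C@@H](Cc2ccccc2)COC1=O)[C@@H]1OC[C@@H]2[C@H]1CO[C@H]2c1cc(OC)c(OCc2ccccc2)c(OC)c1 | intermediate
26 | (Z)-dibutylboron enolate of 25 (aryloxy group and O–B cis) | COc1cc(cc(OC)c1O/C=C(\OB(CCCC)CCCC)N1[C@@H](Cc2ccccc2)COC1=O)[C@@H]1OC[C@@H]2[C@H]1CO[C@H]2c1cc(OC)c(OCc2ccccc2)c(OC)c1 | intermediate
27 | core with O-a–CH[C(=O)Xc(S)]–CH(OH)Ar(T), (2S,3R); O-b benzyl | COc1cc(cc(OC)c1O[C@H](C(=O)N1[C@@H](Cc2ccccc2)COC1=O)[C@H](O)c1ccc(O[Si](C(C)C)(C(C)C)C(C)C)c(OC)c1)[C@@H]1OC[C@@H]2[C@H]1CO[C@H]2c1cc(OC)c(OCc2ccccc2)c(OC)c1 | intermediate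
28 | core with O-a chain (7R,8R): 7-OH, 9-OH, Ar(T); O-b benzyl | COc1cc(cc(OC)c1O[C@H](CO)[C@H](O)c1ccc(O[Si](C(C)C)(C(C)C)C(C)C)c(OC)c1)[C@@H]1OC[C@@H]2[C@H]1CO[C@H]2c1cc(OC)c(OCc2ccccc2)c(OC)c1 | intermediate
29 | core with O-a chain (7R,8R): 7-OH, 9-OTBS, Ar(T); O-b benzyl | COc1cc(cc(OC)c1O[C@H](CO[Si](C)(C)C(C)(C)C)[C@H](O)c1ccc(O[Si](C(C)C)(C(C)C)C(C)C)c(OC)c1)[C@@H]1OC[C@@H]2[C@H]1CO[C@H]2c1cc(OC)c(OCc2ccccc2)c(OC)c1 | intermediate
30 | core with O-a chain (7R,8R): 7-OH, 9-OTBS, Ar(T); O-b free phenol | COc1cc(cc(OC)c1O[C@H](CO[Si](C)(C)C(C)(C)C)[C@H](O)c1ccc(O[Si](C(C)C)(C(C)C)C(C)C)c(OC)c1)[C@@H]1OC[C@@H]2[C@H]1CO[C@H]2c1cc(OC)c(O)c(OC)c1 | intermediate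
31 | core with O-a chain (7R,8R): 7-OH, 9-OTBS, Ar(T); O-b–CH2C(=O)Xc(S) | COc1cc(cc(OC)c1O[C@H](CO[Si](C)(C)C(C)(C)C)[C@H](O)c1ccc(O[Si](C(C)C)(C(C)C)C(C)C)c(OC)c1)[C@@H]1OC[C@@H]2[C@H]1CO[C@H]2c1cc(OC)c(OCC(=O)N2[C@@H](Cc3ccccc3)COC2=O)c(OC)c1 | intermediate
32 | core with O-a chain (7S,8R): 7-OPNB, 9-OTBS, Ar(T); O-b–CH2C(=O)Xc(S) | COc1cc(cc(OC)c1O[C@H](CO[Si](C)(C)C(C)(C)C)[C@@H](OC(=O)c1ccc(cc1)[N+](=O)[O-])c1ccc(O[Si](C(C)C)(C(C)C)C(C)C)c(OC)c1)[C@@H]1OC[C@@H]2[C@H]1CO[C@H]2c1cc(OC)c(OCC(=O)N2[C@@H](Cc3ccccc3)COC2=O)c(OC)c1 | intermediate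
33 | trans-isoeugenol, 2-methoxy-4-[(E)-prop-1-enyl]phenol | COc1cc(/C=C/C)ccc1O | starting material
34 | (4R)-4-benzyl-3-({2-methoxy-4-[(E)-prop-1-enyl]phenoxy}acetyl)oxazolidin-2-one | COc1cc(/C=C/C)ccc1OCC(=O)N1[C@H](Cc2ccccc2)COC1=O | intermediate
35 | (Z)-dibutylboron enolate of 34 (aryloxy group and O–B cis) | COc1cc(/C=C/C)ccc1O/C=C(\OB(CCCC)CCCC)N1[C@H](Cc2ccccc2)COC1=O | intermediate
36 | (4R)-4-benzyl-3-[(2R,3S)-3-hydroxy-2-{2-methoxy-4-[(E)-prop-1-enyl]phenoxy}-3-Ar(T)-propanoyl]oxazolidin-2-one | COc1cc(/C=C/C)ccc1O[C@@H](C(=O)N1[C@H](Cc2ccccc2)COC1=O)[C@@H](O)c1ccc(O[Si](C(C)C)(C(C)C)C(C)C)c(OC)c1 | intermediate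
37 | (1S,2S)-2-{2-methoxy-4-[(E)-prop-1-enyl]phenoxy}-1-Ar(T)-propane-1,3-diol | COc1cc(/C=C/C)ccc1O[C@@H](CO)[C@@H](O)c1ccc(O[Si](C(C)C)(C(C)C)C(C)C)c(OC)c1 | intermediate
38 | (1S,2S)-3-(tert-butyldimethylsilyloxy)-2-{2-methoxy-4-[(E)-prop-1-enyl]phenoxy}-1-Ar(T)-propan-1-ol | COc1cc(/C=C/C)ccc1O[C@@H](CO[Si](C)(C)C(C)(C)C)[C@@H](O)c1ccc(O[Si](C(C)C)(C(C)C)C(C)C)c(OC)c1 | intermediate
39 | (1R,2S)-3-(tert-butyldimethylsilyloxy)-2-{2-methoxy-4-[(E)-prop-1-enyl]phenoxy}-1-Ar(T)-propyl 4-nitrobenzoate | COc1cc(/C=C/C)ccc1O[C@@H](CO[Si](C)(C)C(C)(C)C)[C@H](OC(=O)c1ccc(cc1)[N+](=O)[O-])c1ccc(O[Si](C(C)C)(C(C)C)C(C)C)c(OC)c1 | intermediate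
40 | (1R,2S)-3-(tert-butyldimethylsilyloxy)-2-(4-formyl-2-methoxyphenoxy)-1-Ar(T)-propyl 4-nitrobenzoate | COc1cc(C=O)ccc1O[C@@H](CO[Si](C)(C)C(C)(C)C)[C@H](OC(=O)c1ccc(cc1)[N+](=O)[O-])c1ccc(O[Si](C(C)C)(C(C)C)C(C)C)c(OC)c1 | intermediate
41 | (Z)-dibutylboron enolate of 32 (aryloxy group and O–B cis) | COc1cc(cc(OC)c1O[C@H](CO[Si](C)(C)C(C)(C)C)[C@@H](OC(=O)c1ccc(cc1)[N+](=O)[O-])c1ccc(O[Si](C(C)C)(C(C)C)C(C)C)c(OC)c1)[C@@H]1OC[C@@H]2[C@H]1CO[C@H]2c1cc(OC)c(O/C=C(\OB(CCCC)CCCC)N2[C@@H](Cc3ccccc3)COC2=O)c(OC)c1 | intermediate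
42 | core with O-a chain (7S,8R): 7-OPNB, 9-OTBS, Ar(T); O-b–CH[C(=O)Xc(S)]–CH(OH)–aryl, (2S,3R), the aryl being 3-methoxy-4-oxyphenyl whose oxygen carries the unit 1 chain (7R,8S): 7-OPNB, 9-OTBS, Ar(T) | COc1cc(cc(OC)c1O[C@H](CO[Si](C)(C)C(C)(C)C)[C@@H](OC(=O)c1ccc(cc1)[N+](=O)[O-])c1ccc(O[Si](C(C)C)(C(C)C)C(C)C)c(OC)c1)[C@@H]1OC[C@@H]2[C@H]1CO[C@H]2c1cc(OC)c(O[C@H](C(=O)N2[C@@H](Cc3ccccc3)COC2=O)[C@H](O)c2ccc(O[C@@H](CO[Si](C)(C)C(C)(C)C)[C@H](OC(=O)c3ccc(cc3)[N+](=O)[O-])c3ccc(O[Si](C(C)C)(C(C)C)C(C)C)c(OC)c3)c(OC)c2)c(OC)c1 | intermediate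
43 | core with unit 3 on O-a (7S,8R: 7-OH, 9-OTBS, Ar(T)); unit 2 on O-b (7R,8R: 7-OH, 9-OH) whose aryl oxygen carries unit 1 (7R,8S: 7-OH, 9-OTBS, Ar(T)) | COc1cc(cc(OC)c1O[C@H](CO[Si](C)(C)C(C)(C)C)[C@@H](O)c1ccc(O[Si](C(C)C)(C(C)C)C(C)C)c(OC)c1)[C@@H]1OC[C@@H]2[C@H]1CO[C@H]2c1cc(OC)c(O[C@H](CO)[C@H](O)c2ccc(O[C@@H](CO[Si](C)(C)C(C)(C)C)[C@H](O)c3ccc(O[Si](C(C)C)(C(C)C)C(C)C)c(OC)c3)c(OC)c2)c(OC)c1 | intermediate
44 | CNP0316493.1: core (1S,2R,5S,6R) with unit 3 (7S,8R) on one syringyl oxygen and unit 2 (7R,8R) bearing unit 1 (7R,8S) on the other, all hydroxyls and both guaiacyl phenols free | COc1cc([C@@H](O)[C@H](CO)Oc2ccc([C@@H](O)[C@@H](CO)Oc3c(OC)cc([C@@H]4OC[C@@H]5[C@H]4CO[C@H]5c4cc(OC)c(O[C@H](CO)[C@@H](O)c5ccc(O)c(OC)c5)c(OC)c4)cc3OC)cc2OC)ccc1O | target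

## Step count and least certain steps

Total: 29 steps. Longest linear sequence: 18 steps (1 → 6 → 8 → 10 → 11 → 14 → 15 → 17 → 18 → 25 → 27 → 28 → 29 → 30 → 31 → 32 → 42 → 43 → 44; steps 3–10, 14–20 and 27–29).

**Step 7 (key step, proposed new method).**
- What may go wrong: ionisation of the benzylic, allylic C–O bond of the butenolide by residual silyl triflate, or deprotonation at C6 by fluoride, with loss of enantiopurity or isomerisation of the double bond; capture of the oxocarbenium ion by fluoride, or ylide dimerisation, outrunning the cycloaddition; and endo orientation of the ylide, giving the C2 epimer. The last could be corrected by acid equilibration at the lactone stage, where the exo aryl group is thermodynamically preferred.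
- Fallback (known chemistry): the conjugate addition–aldol road, setting out from 6 and 2 and returning at 17. Aldehyde 6 is converted with propane-1,3-dithiol and BF3·OEt2 into 2-[4-(benzyloxy)-3,5-dimethoxyphenyl]-1,3-dithiane F1. Its lithium anion is added 1,4 to the menthyloxy butenolide A2 and the enolate is trapped with 2 to give the trans,trans lactone F2. The dithiane is hydrolysed (MeI, CaCO3, aqueous MeCN) to the aryl ketone F3. This is reduced under control of the adjacent C5 centre (LiBH(s-Bu)3, THF, −78 °C) to the C6 carbinol F4. LiAlH4 reduces lactone and acetal to the tetraol F5 with release of the auxiliary alcohol. MsCl in pyridine converts F5, through the bis(primary mesylate) F6, into 17 by two 5-exo-tet closures that leave both benzylic C–O bonds intact.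

**Step 5.**
- What may go wrong: slow or poorly selective enzymatic acylation, because the acrylate donor is a weaker and conjugate-addition-prone acyl donor and the aryl group is bulky; this would erode the enantiopurity of 10.
- Fallback: setting out from 8, resolve with the same lipase and vinyl acetate to the (R)-acetate F7, methanolyse (K2CO3, MeOH) to the (R)-alcohol F8 and acylate chemically (acryloyl chloride, Et3N, CH2Cl2, −20 °C), returning at 10.

**Step 9.**
- What may go wrong: competing sulfonylation or ionisation of the electron-rich secondary benzylic hydroxyl, which would scramble C6, or elimination of the primary sulfonate.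
- Fallback: setting out from 14 and avoiding the diol altogether, reduce the lactone to the lactol F9 (i-Bu2AlH, toluene, −78 °C) and deoxygenate its oxocarbenium ion (Et3SiH, BF3·OEt2, CH2Cl2, −78 °C), returning at 17; the O7–C8 and C6–O7 bonds are then never broken.

**Step 20.**
- What may go wrong: SN1 leakage of the oxyphosphonium intermediate at the electron-rich benzylic carbon, giving incomplete inversion (threo/erythro mixtures), or elimination toward the enol ether.
- Fallback: setting out from 31, oxidise C7 with Dess–Martin periodinane to the aryl ketone F10, reduce under chelation control between the ketone and the C8 aryloxy oxygen (Zn(BH4)2, Et2O, −20 °C), which for α-oxygenated ketones delivers the anti, here erythro, alcohol F11, and acylate with 4-nitrobenzoyl chloride and pyridine, returning at 32.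

**Step 25.**
- What may go wrong: the same partial loss of stereochemical fidelity at C7 as in step 20.
- Fallback: setting out from 38, Dess–Martin oxidation to the ketone F12, chelation-controlled reduction with Zn(BH4)2 to the erythro alcohol F13, and acylation with 4-nitrobenzoyl chloride and pyridine, returning at 39.

## Further compounds

F1 | step 7 | 2-[4-(benzyloxy)-3,5-dimethoxyphenyl]-1,3-dithiane | COc1cc(cc(OC)c1OCc1ccccc1)C1SCCCS1
F2 | step 7 | trans,trans conjugate addition–aldol lactone (structure identical with A1) | O=C1O[C@H](O[C@H]2C[C@@H](C)CC[C@@H]2C(C)C)[C@@H](C2(SCCCS2)c2cc(OC)c(OCc3ccccc3)c(OC)c2)[C@@H]1[C@@H](O)c1cc(OC)c(OCC=C)c(OC)c1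
F3 | step 7 | aryl ketone from F2 (dithiane replaced by C=O, other centres unchanged) | O=C1O[C@H](O[C@H]2C[C@@H](C)CC[C@@H]2C(C)C)[C@@H](C(=O)c2cc(OC)c(OCc3ccccc3)c(OC)c2)[C@@H]1[C@@H](O)c1cc(OC)c(OCC=C)c(OC)c1
F4 | step 7 | C6 carbinol from F3, (R) at the new benzylic centre | O=C1O[C@H](O[C@H]2C[C@@H](C)CC[C@@H]2C(C)C)[C@@H]([C@@H](O)c2cc(OC)c(OCc3ccccc3)c(OC)c2)[C@@H]1[C@@H](O)c1cc(OC)c(OCC=C)c(OC)c1
F5 | step 7 | (1R,2S,3S,4R)-1-[4-(allyloxy)-3,5-dimethoxyphenyl]-4-[4-(benzyloxy)-3,5-dimethoxyphenyl]-2,3-bis(hydroxymethyl)butane-1,4-diol | COc1cc(cc(OC)c1OCC=C)[C@H](O)[C@H](CO)[C@@H](CO)[C@@H](O)c1cc(OC)c(OCc2ccccc2)c(OC)c1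
F6 | step 7 | bis(primary methanesulfonate) of F5 | COc1cc(cc(OC)c1OCC=C)[C@H](O)[C@H](COS(C)(=O)=O)[C@@H](COS(C)(=O)=O)[C@@H](O)c1cc(OC)c(OCc2ccccc2)c(OC)c1
F7 | step 5 | (1R)-1-[4-(benzyloxy)-3,5-dimethoxyphenyl]prop-2-en-1-yl acetate | CC(=O)O[C@H](C=C)c1cc(OC)c(OCc2ccccc2)c(OC)c1
F8 | step 5 | (1R)-1-[4-(benzyloxy)-3,5-dimethoxyphenyl]prop-2-en-1-ol | O[C@H](C=C)c1cc(OC)c(OCc2ccccc2)c(OC)c1
F9 | step 9 | (1R,2R,5S,6R)-2-[4-(allyloxy)-3,5-dimethoxyphenyl]-6-[4-(benzyloxy)-3,5-dimethoxyphenyl]-3,7-dioxabicyclo[3.3.0]octan-8-ol (lactol, either anomer) | COc1cc(cc(OC)c1OCC=C)[C@@H]1OC[C@@H]2[C@H]1C(O)O[C@H]2c1cc(OC)c(OCc2ccccc2)c(OC)c1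
F10 | step 20 | C7 ketone from 31 (C8 R; 9-OTBS; Ar(T); O-b–CH2C(=O)Xc(S)) | COc1cc(cc(OC)c1O[C@H](CO[Si](C)(C)C(C)(C)C)C(=O)c1ccc(O[Si](C(C)C)(C(C)C)C(C)C)c(OC)c1)[C@@H]1OC[C@@H]2[C@H]1CO[C@H]2c1cc(OC)c(OCC(=O)N2[C@@H](Cc3ccccc3)COC2=O)c(OC)c1
F11 | step 20 | erythro alcohol (7S,8R) corresponding to 31 | COc1cc(cc(OC)c1O[C@H](CO[Si](C)(C)C(C)(C)C)[C@@H](O)c1ccc(O[Si](C(C)C)(C(C)C)C(C)C)c(OC)c1)[C@@H]1OC[C@@H]2[C@H]1CO[C@H]2c1cc(OC)c(OCC(=O)N2[C@@H](Cc3ccccc3)COC2=O)c(OC)c1
F12 | step 25 | (2S)-3-(tert-butyldimethylsilyloxy)-2-{2-methoxy-4-[(E)-prop-1-enyl]phenoxy}-1-Ar(T)-propan-1-one | COc1cc(/C=C/C)ccc1O[C@@H](CO[Si](C)(C)C(C)(C)C)C(=O)c1ccc(O[Si](C(C)C)(C(C)C)C(C)C)c(OC)c1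
F13 | step 25 | (1R,2S)-3-(tert-butyldimethylsilyloxy)-2-{2-methoxy-4-[(E)-prop-1-enyl]phenoxy}-1-Ar(T)-propan-1-ol | COc1cc(/C=C/C)ccc1O[C@@H](CO[Si](C)(C)C(C)(C)C)[C@H](O)c1ccc(O[Si](C(C)C)(C(C)C)C(C)C)c(OC)c1
A1 | alternative 1 | trans,trans lactone: 3-[(R)-hydroxy(4-allyloxy-3,5-dimethoxyphenyl)methyl]-4-[2-(4-benzyloxy-3,5-dimethoxyphenyl)-1,3-dithian-2-yl]-5-[(1S,2R,5S)-menthyloxy]oxolan-2-one | O=C1O[C@H](O[C@H]2C[C@@H](C)CC[C@@H]2C(C)C)[C@@H](C2(SCCCS2)c2cc(OC)c(OCc3ccccc3)c(OC)c2)[C@@H]1[C@@H](O)c1cc(OC)c(OCC=C)c(OC)c1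
A2 | alternative 1 | (5S)-5-{[(1S,2R,5S)-5-methyl-2-(propan-2-yl)cyclohexyl]oxy}furan-2(5H)-one | O=C1O[C@H](O[C@H]2C[C@@H](C)CC[C@@H]2C(C)C)C=C1
A3 | alternative 1 | 2-[4-(benzyloxy)-3,5-dimethoxyphenyl]-1,3-dithiane | COc1cc(cc(OC)c1OCc1ccccc1)C1SCCCS1
A4 | alternative 2 | (1S,2R,5S,6R)-2-[4-(benzyloxy)-3,5-dimethoxyphenyl]-6-[4-(tert-butyldimethylsilyloxy)-3,5-dimethoxyphenyl]-3,7-dioxabicyclo[3.3.0]octane | COc1cc(cc(OC)c1OCc1ccccc1)[C@@H]1OC[C@@H]2[C@H]1CO[C@H]2c1cc(OC)c(O[Si](C)(C)C(C)(C)C)c(OC)c1
A5 | alternative 2 | 2-{(S)-[4-(benzyloxy)-3,5-dimethoxyphenyl][(E)-3-(4-tert-butyldimethylsilyloxy-3,5-dimethoxyphenyl)prop-2-enyloxy]methyl}oxirane (either configuration at the oxirane carbon) | COc1cc(cc(OC)c1OCc1ccccc1)[C@H](OC/C=C/c1cc(OC)c(O[Si](C)(C)C(C)(C)C)c(OC)c1)C1CO1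
A6 | alternative 3 | (1R,2R,5R,6R)-2,6-bis[4-(benzyloxy)-3,5-dimethoxyphenyl]-3,7-dioxabicyclo[3.3.0]octane-4,8-dione | COc1cc(cc(OC)c1OCc1ccccc1)[C@@H]1OC(=O)[C@@H]2[C@H]1C(=O)O[C@H]2c1cc(OC)c(OCc2ccccc2)c(OC)c1
A7 | alternative 3 | (4R,8R)-4,8-bis[4-(benzyloxy)-3,5-dimethoxyphenyl]-1,5-dioxocane-2,6-dione | O=C1C[C@H](c2cc(OC)c(OCc3ccccc3)c(OC)c2)OC(=O)C[C@H](c2cc(OC)c(OCc3ccccc3)c(OC)c2)O1
A8 | alternative 3 | (3R)-3-[4-(benzyloxy)-3,5-dimethoxyphenyl]-3-hydroxypropanoic acid | OC(=O)C[C@@H](O)c1cc(OC)c(OCc2ccccc2)c(OC)c1
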